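Read the south-west flask at 2.0 min and hold that time against two others: the time the charge needs to reach the pool of intermediate B and target, and the time that pool needs to drain.

    capture agent + intermediate A → trapped intermediate (k1 = 3.5 /M/s)
    intermediate A → intermediate B (k2 = 0.017 /s)
    starting material → intermediate A (k3 = 0.011 /s)
    intermediate B ⇌ target (K4 = 1.1, k4 = 0.030 /s)
    starting material → intermediate B (k5 = 0.022 /s)
    target → over-reaction product (k6 = 0.0059 /s)

all flasks: capture agent 0.500 mM

| charge | starting material | time | remark |
|---|---|---|---|
| west | 10 mM (fed, over 2.00 min) | 2.0 min | all but starting material at the start; starting material goes in evenly over 2.00 min, the run ends at 2.0 min |
| south-west | 10 mM | 2.0 min | everything together in a closed stirred flask, run for 2.0 min |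
| north | 10 mM |  | a single well-mixed tank run continuously and read at steady state, 2.0 min in it on average |

* the set-up with the highest amount of target at the outlet or at the end, in percent of the starting material put in ("none" if the first two lie within 2 percentage points) (west / south-west / north / none)
* amount of target at the outlet or at the end, in percent of the starting material put in, west
* amount of target at the outlet or at the end, in percent of the starting material put in, south-west
* amount of target at the outlet or at the end, in percent of the starting material put in, north

- the stated concentrations are those of everything mixed, before any reaction; amounts are the same in each set-up
- the feed brings no volume worth counting
- run time (west): 2.0 min

1. Treat intermediate B and target as one pool, a pre-equilibrium, because they relax in 0.291 min, shorter than the reading time. Target then holds 52.4% of the pool.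

2. Let that share leak to over-reaction product. The pool then lasts 5.39 min on average; call this the drain time.

3. Object that the pool starts empty. Set capture aside, because at the starting concentration of capture agent it takes intermediate A at 0.00175 /s, slower than the 0.017 /s of the step to intermediate B. Starting material then needs 0.505 min on average, and the 33.3% of it that goes through intermediate A needs 0.980 min more, so the fill time is 0.832 min. The south-west reading falls later than one fill time and earlier than one drain time.

4. Reckon south-west with one exponential lag for filling and one for draining. The pool comes to 73.3% of the charge.

5. Object that target arrives one relaxation behind the pool. Use the lag 1.12 min for target, which gives 35.1% of the charge. Commit to this.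

6. In west the feed spreads ages evenly up to 2.00 min, with mean 1.00 min. Averaging the same lag over those ages gives 27.1%. Object that one exponential credits the youngest parcels too early, and take this figure as high.

7. In north residence times are spread exponentially with mean 2.0 min, which gives 24.5%. South-west comes first in this reckoning.

The forecast names south-west, with 22.4% for west, 34.7% for south-west and 22.7% for north, on the ground that “the network behaves almost linearly”. It stands lower than my reckoning for west and for north.

South-west gives 34.6%, against 22.4% in west and 22.7% in north, so south-west is best. South-west also holds 38.8% as intermediate B, which makes a pool of 73.4% of the charge. Left until 20.0 min, south-west stands past the drain time, which puts target at 1.50%; the flask gives 1.75%. West, younger on average by 1.00 min, should then stand higher by a factor 1.20; it gives 2.10%, a ratio of 1.20.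

The numbers belong to no real substance.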